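**Retrosynthetic overview**

- The last step removes the two methyl ethers of unit B (6,7-dimethyl ether of the target) with BBr3.
- The strategy rests on benzene ring A of the 7-hydroxycoumarin-6-yl half. Its adjacent carbons C6 (aryl ether) and C7 (hydroxyl) are a two-carbon unit at the aryloxyacetic acid level. The other atoms (C4a, C5, C8, C8a and the pyranone O1-C2-C3-C4) are those of 2H,7H-pyrano[4,3-b]pyran-2,7-dione, whose O6-C7(=O) bridge can leave as CO2. Ring A is therefore cut at C5-C6 and C7-C8.
- The dipyrone comes from di-tert-butyl 3-oxoglutarate: one formyl-level carbon is added, the 4-hydroxy-2-pyrone ring (O6 ring) is closed, the 5-carboxyl is taken down to the aldehyde, and the O1 lactone ring is closed with a ketenylidene ylide.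
- The unit B partner comes from 3,4,5-trimethoxyphenol: ortho-formylation, pivalate on the phenol oxygen, chelation-controlled cleavage of the methoxy group next to the formyl group, O-alkylation with bromoacetate, Z-olefination and lactonisation, then bis-silylation of the acid.
- Ring order: O6 pyranone, then O1 pyranone of the dipyrone; coumarin lactone of unit B; benzene ring A last.

Key step: step 12

Remark: the target is achiral; the only stereochemical element in the route is the Z alkene of the cinnamate that closes the unit B lactone.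

**Route**

Step 1
Reactants: 1 di-tert-butyl 3-oxopentanedioate
Product: 3 4-hydroxy-6-oxo-6H-pyran-3-carboxylic acid, via enaminone diester 2 (not isolated)
Conditions: Me2NCH(OMe)2 (1.0 equiv), toluene, 25 °C; evaporate; then CF3CO2H/CH2Cl2, 25 °C
Reagents that add atoms: N,N-dimethylformamide dimethyl acetal, COC(OC)N(C)C
Why: Amide acetal condensation at one activated methylene gives the enaminone, and in acid the distal ester carbonyl oxygen adds to the iminium carbon with loss of dimethylamine and isobutene (addition-elimination lactonisation) while the second tert-butyl ester is cleaved, so the free acid forms without hot aqueous acid that would open and decarboxylate a 4-hydroxy-2-pyrone.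

Step 2
Reactants: 3 4-hydroxy-6-oxo-6H-pyran-3-carboxylic acid
Product: 4 S-ethyl 4-hydroxy-6-oxo-6H-pyran-3-carbothioate
Conditions: EtSH, DCC, DMAP (cat.), CH2Cl2/THF, 0 to 25 °C
Reagents that add atoms: ethanethiol, CCS
Why: Steglich thioesterification should work because the hydrogen-bonded enol is a poor nucleophile and any O-acylated pyrone that forms is itself an activated ester that the thiol converts to the same thioester.

Step 3
Reactants: 4 S-ethyl 4-hydroxy-6-oxo-6H-pyran-3-carbothioate
Product: 5 4-hydroxy-6-oxo-6H-pyran-3-carbaldehyde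
Conditions: Et3SiH, Pd/C, acetone, 25 °C
Reagents that add atoms: none
Why: The Fukuyama reduction turns a thioester into an aldehyde under neutral conditions through an acylpalladium hydride, and it leaves lactones and acidic hydroxyl groups alone.

Step 4
Reactants: 5 4-hydroxy-6-oxo-6H-pyran-3-carbaldehyde
Product: 7 2H,7H-pyrano[4,3-b]pyran-2,7-dione, via acyl ylide ester 6 (not isolated)
Conditions: Ph3P=C=C=O (1.1 equiv), THF, 65 °C, Ar; anhydrous isolation
Reagents that add atoms: (triphenylphosphoranylidene)ketene, O=C=C=P(c1ccccc1)(c1ccccc1)c1ccccc1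
Why: The acidic enol adds across the cumulated ylide to give an ester-stabilised ylide held next to the formyl group, and the intramolecular Wittig reaction closes the unsaturated lactone with the cis C3=C4 bond (the coumarin synthesis from salicylaldehydes, applied to a vinylogous acid).

Step 5
Reactants: 8 3,4,5-trimethoxyphenol
Product: 10 2-hydroxy-4,5,6-trimethoxybenzaldehyde, via salicyl alcohol 9 (not isolated)
Conditions: MgCl2, Et3N, (CH2O)n, MeCN, reflux; then 1 M HCl
Reagents that add atoms: formaldehyde (as paraformaldehyde), C=O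
Why: The magnesium phenoxide directs hydroxymethylation to the ortho carbon (the two ortho positions are equivalent by symmetry) and a second formaldehyde takes up hydride to give the salicylaldehyde (Casnati-Skattebøl ortho-formylation).

Step 6
Reactants: 10 2-hydroxy-4,5,6-trimethoxybenzaldehyde
Product: 11 2-formyl-3,4,5-trimethoxyphenyl 2,2-dimethylpropanoate
Conditions: t-BuCOCl, Et3N, DMAP (cat.), CH2Cl2, 0 to 25 °C
Reagents that add atoms: pivaloyl chloride, CC(C)(C)C(Cl)=O
Why: Simple O-acylation masks the oxygen that will become the lactone oxygen O1 of unit B with a hindered ester that is not a chelating ether and withstands BCl3 and carbonate.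

Step 7
Reactants: 11 2-formyl-3,4,5-trimethoxyphenyl 2,2-dimethylpropanoate
Product: 12 2-formyl-3-hydroxy-4,5-dimethoxyphenyl 2,2-dimethylpropanoate
Conditions: BCl3 (1.5 equiv), CH2Cl2, -78 to 0 °C; then H2O
Reagents that add atoms: none
Why: Chelation-controlled Lewis acid ether cleavage: boron binds the formyl oxygen and the only ortho methoxy group in a six-membered chelate, so chloride removes that methyl group alone and frees the future C5 oxygen of unit B.

Step 8
Reactants: 12 2-formyl-3-hydroxy-4,5-dimethoxyphenyl 2,2-dimethylpropanoate; 13 methyl bromoacetate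
Product: 14 methyl {3-[(2,2-dimethylpropanoyl)oxy]-2-formyl-5,6-dimethoxyphenoxy}acetate
Conditions: K2CO3, acetone, 25 °C
Reagents that add atoms: none
Why: Williamson etherification of the single free phenol with a reactive alpha-bromo ester should be clean at room temperature, below the temperature at which ortho-formyl aryloxyacetates cyclise to benzofurans.

Step 9
Reactants: 14 methyl {3-[(2,2-dimethylpropanoyl)oxy]-2-formyl-5,6-dimethoxyphenoxy}acetate
Product: 15 methyl (2Z)-3-{6-[(2,2-dimethylpropanoyl)oxy]-3,4-dimethoxy-2-(2-methoxy-2-oxoethoxy)phenyl}prop-2-enoate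
Conditions: (CF3CH2O)2P(O)CH2CO2Me, KN(SiMe3)2, 18-crown-6, THF, -78 °C
Reagents that add atoms: methyl bis(2,2,2-trifluoroethyl)phosphonoacetate, COC(=O)CP(=O)(OCC(F)(F)F)OCC(F)(F)F
Why: The Still-Gennari olefination should give the Z enoate under kinetic control (fast, irreversible elimination from the trifluoroethyl phosphonate adduct), which places the ester cis to the aryl ring as lactonisation requires.

Step 10
Reactants: 15 methyl (2Z)-3-{6-[(2,2-dimethylpropanoyl)oxy]-3,4-dimethoxy-2-(2-methoxy-2-oxoethoxy)phenyl}prop-2-enoate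
Product: 17 [(6,7-dimethoxy-2-oxo-2H-chromen-5-yl)oxy]acetic acid, via Z-configured hydroxy diacid 16 (not isolated)
Conditions: LiOH, THF/H2O, 25 °C; then 2 M HCl to pH 1
Reagents that add atoms: lithium hydroxide, [Li+].[OH-]
Why: Saponification cleaves the pivalate and both methyl esters, and on acidification the cis ortho-hydroxycinnamic acid lactonises spontaneously to the coumarin while the glycolic acid stays free.

Step 11
Reactants: 17 [(6,7-dimethoxy-2-oxo-2H-chromen-5-yl)oxy]acetic acid
Product: 19 5-{[2,2-bis(trimethylsilyloxy)ethenyl]oxy}-6,7-dimethoxy-2H-chromen-2-one, via trimethylsilyl ester 18 (not isolated)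
Conditions: Me3SiCl, Et3N, THF, 0 °C; then Me3SiCl, LiN(SiMe3)2, THF, -78 to 25 °C; filter and concentrate under Ar, use crude
Reagents that add atoms: chlorotrimethylsilane, C[Si](C)(C)Cl
Why: Enolisation of the silyl ester, whose alpha-hydrogens are acidified by the aryloxy group, by a hindered amide base with the chlorosilane already present traps the enolate at once as the bis(silyl) ketene acetal (Ainsworth-type silylation) and leaves the coumarin lactone untouched.

Step 12
Reactants: 7 2H,7H-pyrano[4,3-b]pyran-2,7-dione; 19 5-{[2,2-bis(trimethylsilyloxy)ethenyl]oxy}-6,7-dimethoxy-2H-chromen-2-one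
Product: 23 6-[(6,7-dimethoxy-2-oxo-2H-chromen-5-yl)oxy]-7-hydroxy-2H-chromen-2-one, via bridged lactone adduct 20 (not isolated), via dihydrocoumarin silyl ketal 21 (not isolated), via aryl silyl ether 22 (not isolated)
Conditions: 19 (1.5 equiv), toluene/MeCN, 25 to 90 °C, Ar; then 1 M HCl, THF, 25 °C
Reagents that add atoms: none
Why: Proposed new method: the aryloxy-bearing carbon of the electron-rich ketene acetal should add to C5 of 7, the oxygen-substituted end of the only cyclic s-cis diene (C5=C4a-C8a=C8) and the delta-carbon of both lactone carbonyls, and the silyl oxocarbenium carbon then closes on C8 to give the bridged lactone 20, which loses CO2 by retro-[4+2] to 21 and then trimethylsilanol (hydrogen from C6, one siloxy group from C7) to the arene 22, desilylated on acidic work-up. The closest known reaction type is the inverse-electron-demand Diels-Alder reaction of coumalates and 3-carbomethoxy-2-pyrones with ketene acetals, which gives alkoxy- or hydroxyarenes after loss of CO2 and an alcohol; a fused dipyrone and a bis(silyl) ketene acetal of an aryloxyacetic acid have not been used in it. Benzene ring A is closed by this [4+2] annulation (probably stepwise, Michael addition then Claisen-type closure), which forms C5-C6 and C7-C8, followed by extrusion and 1,2-elimination. The stereocentres of 20 and 21 are destroyed on aromatisation, so none needs control. The step needs regiochemistry (aryloxy carbon to C5, acetal carbon to C8) and ring selectivity (O6 ring, not O1 ring): the first follows from pairing the nucleophilic CH of 19 with the doubly vinylogous electrophilic C5, the second from the O1 ring being cross-conjugated with no lactone-bridged diene, so it survives as the coumarin pyranone. Because C7 carries no hydrogen, only loss of trimethylsilanol can aromatise the ring, which fixes the hydroxyl at C7 and the aryl ether at C6.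

Step 13
Reactants: 23 6-[(6,7-dimethoxy-2-oxo-2H-chromen-5-yl)oxy]-7-hydroxy-2H-chromen-2-one
Product: 24 6-[(6,7-dihydroxy-2-oxo-2H-chromen-5-yl)oxy]-7-hydroxy-2H-chromen-2-one
Conditions: BBr3 (8 equiv), CH2Cl2, -78 to 25 °C; then MeOH/H2O
Reagents that add atoms: none
Why: Lewis acid cleavage of the two aryl methyl ethers (BBr3 demethylation) should leave the diaryl ether and both coumarin lactones intact, as these do not undergo SN2 dealkylation.

**Compound list**

1 | di-tert-butyl 3-oxopentanedioate | CC(C)(C)OC(=O)CC(=O)CC(=O)OC(C)(C)C | starting material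
2 | di-tert-butyl 2-[(dimethylamino)methylidene]-3-oxopentanedioate (alkene geometry not defined) | CN(C)C=C(C(=O)OC(C)(C)C)C(=O)CC(=O)OC(C)(C)C | intermediate
3 | 4-hydroxy-6-oxo-6H-pyran-3-carboxylic acid | OC(=O)C1=COC(=O)C=C1O | intermediate
4 | S-ethyl 4-hydroxy-6-oxo-6H-pyran-3-carbothioate | CCSC(=O)C1=COC(=O)C=C1O | intermediate
5 | 4-hydroxy-6-oxo-6H-pyran-3-carbaldehyde | O=CC1=COC(=O)C=C1O | intermediate
6 | 5-formyl-2-oxo-2H-pyran-4-yl (triphenyl-λ5-phosphanylidene)acetate | O=CC1=COC(=O)C=C1OC(=O)C=P(c1ccccc1)(c1ccccc1)c1ccccc1 | intermediate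
7 | 2H,7H-pyrano[4,3-b]pyran-2,7-dione | O=C1C=CC2=COC(=O)C=C2O1 | intermediate
8 | 3,4,5-trimethoxyphenol | COc1cc(O)cc(OC)c1OC | starting material
9 | 2-(hydroxymethyl)-3,4,5-trimethoxyphenol | COc1cc(O)c(CO)c(OC)c1OC | intermediate
10 | 2-hydroxy-4,5,6-trimethoxybenzaldehyde | COc1cc(O)c(C=O)c(OC)c1OC | intermediate
11 | 2-formyl-3,4,5-trimethoxyphenyl 2,2-dimethylpropanoate | COc1cc(OC(=O)C(C)(C)C)c(C=O)c(OC)c1OC | intermediate
12 | 2-formyl-3-hydroxy-4,5-dimethoxyphenyl 2,2-dimethylpropanoate | COc1cc(OC(=O)C(C)(C)C)c(C=O)c(O)c1OC | intermediate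
13 | methyl bromoacetate | COC(=O)CBr | starting material
14 | methyl {3-[(2,2-dimethylpropanoyl)oxy]-2-formyl-5,6-dimethoxyphenoxy}acetate | COC(=O)COc1c(OC)c(OC)cc(OC(=O)C(C)(C)C)c1C=O | intermediate
15 | methyl (2Z)-3-{6-[(2,2-dimethylpropanoyl)oxy]-3,4-dimethoxy-2-(2-methoxy-2-oxoethoxy)phenyl}prop-2-enoate | COC(=O)COc1c(OC)c(OC)cc(OC(=O)C(C)(C)C)c1/C=C\C(=O)OC | intermediate
16 | (2Z)-3-[2-(carboxymethoxy)-6-hydroxy-3,4-dimethoxyphenyl]prop-2-enoic acid | OC(=O)COc1c(OC)c(OC)cc(O)c1/C=C\C(=O)O | intermediate
17 | [(6,7-dimethoxy-2-oxo-2H-chromen-5-yl)oxy]acetic acid | OC(=O)COc1c(OC)c(OC)cc2oc(=O)ccc12 | intermediate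
18 | trimethylsilyl [(6,7-dimethoxy-2-oxo-2H-chromen-5-yl)oxy]acetate | C[Si](C)(C)OC(=O)COc1c(OC)c(OC)cc2oc(=O)ccc12 | intermediate
19 | 5-{[2,2-bis(trimethylsilyloxy)ethenyl]oxy}-6,7-dimethoxy-2H-chromen-2-one | C[Si](C)(C)OC(O[Si](C)(C)C)=COc1c(OC)c(OC)cc2oc(=O)ccc12 | intermediate
20 | [4+2] adduct of 7 and 19: lactone O6-C7(=O) bridging C5 and C8, new C6 bearing the aryloxy group, new C7 bearing two trimethylsilyloxy groups, C4a=C8a double bond (mixture of diastereomers, configuration not defined) | O=C1C=CC2=C(O1)C3C(=O)OC2C(Oc4c(OC)c(OC)cc5oc(=O)ccc45)C3(O[Si](C)(C)C)O[Si](C)(C)C | intermediate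
21 | 6-[(6,7-dimethoxy-2-oxo-2H-chromen-5-yl)oxy]-7,7-bis(trimethylsilyloxy)-6,7-dihydro-2H-chromen-2-one (racemic) | O=C1C=CC2=CC(Oc3c(OC)c(OC)cc4oc(=O)ccc34)C(O[Si](C)(C)C)(O[Si](C)(C)C)C=C2O1 | intermediate
22 | 6-[(6,7-dimethoxy-2-oxo-2H-chromen-5-yl)oxy]-7-(trimethylsilyloxy)-2H-chromen-2-one | C[Si](C)(C)Oc1cc2oc(=O)ccc2cc1Oc1c(OC)c(OC)cc2oc(=O)ccc12 | intermediate
23 | 6-[(6,7-dimethoxy-2-oxo-2H-chromen-5-yl)oxy]-7-hydroxy-2H-chromen-2-one | O=c1ccc2cc(Oc3c(OC)c(OC)cc4oc(=O)ccc34)c(O)cc2o1 | intermediate
24 | 6-[(6,7-dihydroxy-2-oxo-2H-chromen-5-yl)oxy]-7-hydroxy-2H-chromen-2-one | O=c1ccc2cc(Oc3c(O)c(O)cc4oc(=O)ccc34)c(O)cc2o1 | target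

**Step count**

Total: 13 steps. Longest linear sequence: 9 steps (8 to 24, steps 5 to 13). The dipyrone branch is 4 steps (1 to 7) before the convergent step 12.

**Steps most likely to fail**

1. Step 12 (the proposed new method). The addition at C5 may not be followed by ring closure: silyl transfer to the dienolate oxygen and electrocyclic opening of the 6H-pyranolate would give an open dienoic silyl ester. The ketene acetal may also add at C4 of the cross-conjugated lactone, or adventitious water may cleave the activated enol lactone before cycloaddition.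
Fallback (known chemistry only; sets out from 12, returns at 24): the diaryl ether is made by copper-mediated O-arylation and the unit B lactone is closed afterwards. Commercial 5-bromo-2-hydroxy-4-methoxybenzaldehyde with Ph3P=C=C=O should give 6-bromo-7-methoxy-2H-chromen-2-one F1. Miyaura borylation (bis(pinacolato)diboron, Pd(dppf)Cl2, KOAc, dioxane) should give 7-methoxy-6-(4,4,5,5-tetramethyl-1,3,2-dioxaborolan-2-yl)-2H-chromen-2-one F2. Chan-Lam coupling of phenol 12 with F2 (Cu(OAc)2, pyridine, B(OH)3, 4 Å sieves, MeCN, air) should give 2-formyl-4,5-dimethoxy-3-[(7-methoxy-2-oxo-2H-chromen-6-yl)oxy]phenyl 2,2-dimethylpropanoate F3. Still-Gennari olefination as in step 9 should give methyl (2Z)-3-{6-[(2,2-dimethylpropanoyl)oxy]-3,4-dimethoxy-2-[(7-methoxy-2-oxo-2H-chromen-6-yl)oxy]phenyl}prop-2-enoate F4. LiOH followed by acid as in step 10 should give 6-[(6,7-dimethoxy-2-oxo-2H-chromen-5-yl)oxy]-7-methoxy-2H-chromen-2-one F5, and BBr3 cleaves all three methyl ethers to 24.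

2. Step 4. The strongly acidic enol may only protonate the cumulated ylide to an unreactive ion pair so that O-acylation and ring closure stall, and the activated enol lactone may open hydrolytically during isolation.
Fallback (sets out from 5, returns at 7): Knoevenagel condensation of 5 with Meldrum's acid (pyridine cat., MeCN, 60 °C), with lactonisation by the enol oxygen and loss of acetone, should give 2,7-dioxo-2H,7H-pyrano[4,3-b]pyran-3-carboxylic acid F6. Silver-catalysed protodecarboxylation (Ag2CO3, AcOH, DMSO, 120 °C) then gives 7.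

3. Step 3. Palladium hydride species may reduce the pyranone double bonds or over-reduce the aldehyde, and the thiol by-product may poison the catalyst; self-acylation in step 2 could also limit the supply of thioester.
Fallback (sets out from 3, returns at 5): a reduce-then-oxidise sequence that avoids the thioester. Chemoselective reduction of the carboxylic acid with BH3·SMe2 (THF, 0 °C) should give 4-hydroxy-5-(hydroxymethyl)-2H-pyran-2-one F7, and MnO2 (EtOAc, 25 °C) should oxidise this vinylogous allylic alcohol to aldehyde 5.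

**Further compounds**

F1 | step 12 | 6-bromo-7-methoxy-2H-chromen-2-one | COc1cc2oc(=O)ccc2cc1Br
F2 | step 12 | 7-methoxy-6-(4,4,5,5-tetramethyl-1,3,2-dioxaborolan-2-yl)-2H-chromen-2-one | COc1cc2oc(=O)ccc2cc1B1OC(C)(C)C(C)(C)O1
F3 | step 12 | 2-formyl-4,5-dimethoxy-3-[(7-methoxy-2-oxo-2H-chromen-6-yl)oxy]phenyl 2,2-dimethylpropanoate | COc1cc(OC(=O)C(C)(C)C)c(C=O)c(Oc2cc3ccc(=O)oc3cc2OC)c1OC
F4 | step 12 | methyl (2Z)-3-{6-[(2,2-dimethylpropanoyl)oxy]-3,4-dimethoxy-2-[(7-methoxy-2-oxo-2H-chromen-6-yl)oxy]phenyl}prop-2-enoate | COC(=O)/C=C\c1c(Oc2cc3ccc(=O)oc3cc2OC)c(OC)c(OC)cc1OC(=O)C(C)(C)C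
F5 | step 12 | 6-[(6,7-dimethoxy-2-oxo-2H-chromen-5-yl)oxy]-7-methoxy-2H-chromen-2-one | COc1cc2oc(=O)ccc2cc1Oc1c(OC)c(OC)cc2oc(=O)ccc12
F6 | step 4 | 2,7-dioxo-2H,7H-pyrano[4,3-b]pyran-3-carboxylic acid | OC(=O)C1=CC2=COC(=O)C=C2OC1=O
F7 | step 3 | 4-hydroxy-5-(hydroxymethyl)-2H-pyran-2-one | O=C1C=C(O)C(CO)=CO1
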